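**Retrosynthetic overview**

1. Target 29 comes from triol 28 by acetylation of the equatorial C2–OH and the primary C15–OH. The ring-A oxygens come from the Δ1-3-silyloxy diene 22: C3–OH is oxidised to the Δ1-3-enone, C2–O is introduced by enolate hydroxylation from the open face, and the C3 ketone is reduced to the axial alcohol.
2. Ring B of 22 is closed in one operation from the monocyclic phosphonium salt 19: Claisen rearrangement (C9–C10) of a (Z)-enol ether carried on the C2 oxygen, then intramolecular Wittig reaction (C7=C8) of the released methyl ketone with the ylide on the C5 side chain.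
3. Enabling feature: in ring A the C2 oxygen is allylic to C1=C10 (O–C2–C1=C10). An O-bound enol ether of the C8 ketone therefore delivers C9 to C10 through a six-atom [3,3] array on the face that carries the oxygen, and C7 on the two-carbon arm at C5 then lies 1,6 to the new C8 carbonyl.
4. 19 comes from the ring-A allylic acetate 10 and the gem-dibromide 16 by Takai alkylidenation (acetate C=O becomes C8, acetate CH3 becomes C17, the dibromide carbon becomes C9).
5. Ring A is not constructed: it comes from (R)-α-ionone (C5 stereocentre; C6–C7 after excision of the acetyl group by Baeyer–Villiger oxidation). C9 and C11–C16 come from geraniol. Ring order: A (chiral pool), then B (step 15).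

Key step: step 15

Remark: atom numbers C1–C20 are those of the (ent-)labdane skeleton of the target and are also used for the ring-A fragments; (R)-(+)-α-ionone of high enantiomeric purity is assumed to be commercially available.

**Route**

Step 1
Reactants: 1 (R)-α-ionone
Product: 2 (R)-7,8-dihydro-α-ionone
Conditions: [(Ph3P)CuH]6 (3 mol %), H2 (35 bar), t-BuOH (1 equiv), benzene, 23 °C
Reagents that add atoms: none
Why: Copper hydride conjugate reduction delivers hydride only to the β-carbon of the side-chain enone, so the isolated trisubstituted ring alkene and the C5 stereocentre should be untouched under these neutral conditions.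

Step 2
Reactants: 2 (R)-7,8-dihydro-α-ionone
Product: 3 (4R)-3,5,5-trimethyl-4-(3-oxobutyl)cyclohex-2-en-1-one
Conditions: Rh2(cap)4 (1 mol %), t-BuOOH (5 equiv), K2CO3 (0.5 equiv), CH2Cl2, 23 °C
Reagents that add atoms: tert-butyl hydroperoxide, CC(C)(C)OO
Why: Rh(II)-catalysed allylic C–H oxidation should convert the only allylic methylene (C2) into the enone carbonyl, as known for α-ionone-type cyclohexenes, leaving the hindered tertiary C5–H alone.

Step 3
Reactants: 3 (4R)-3,5,5-trimethyl-4-(3-oxobutyl)cyclohex-2-en-1-one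
Product: 4 2-[(1R)-2,6,6-trimethyl-4-oxocyclohex-2-en-1-yl]ethyl acetate
Conditions: mCPBA (2 equiv), CF3CO2H (0.2 equiv), CH2Cl2, 23 °C
Reagents that add atoms: 3-chloroperbenzoic acid, OOC(=O)c1cccc(Cl)c1
Why: Baeyer–Villiger oxidation should take place at the saturated methyl ketone (primary alkyl C7 migrates in preference to methyl), because the conjugated, electron-poor enone is much less reactive towards the peracid.

Step 4
Reactants: 4 2-[(1R)-2,6,6-trimethyl-4-oxocyclohex-2-en-1-yl]ethyl acetate
Product: 5 (4R)-4-(2-hydroxyethyl)-3,5,5-trimethylcyclohex-2-en-1-one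
Conditions: K2CO3 (0.2 equiv), MeOH, 0 °C
Reagents that add atoms: none
Why: Base-catalysed transesterification (methanolysis) should free the primary alcohol under conditions too mild to deprotonate the γ-position (C5) of the enone.

Step 5
Reactants: 5 (4R)-4-(2-hydroxyethyl)-3,5,5-trimethylcyclohex-2-en-1-one
Product: 6 (4R)-4-(2-bromoethyl)-3,5,5-trimethylcyclohex-2-en-1-one
Conditions: CBr4, PPh3, CH2Cl2, 0 °C
Reagents that add atoms: carbon tetrabromide, BrC(Br)(Br)Br
Why: The Appel reaction converts the unhindered primary alcohol into the bromide by SN2 displacement of the oxyphosphonium group, and the enone is inert.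

Step 6
Reactants: 6 (4R)-4-(2-bromoethyl)-3,5,5-trimethylcyclohex-2-en-1-one
Product: 8 (4S,6R)-4-(2-bromoethyl)-6-[(tert-butyldimethylsilyl)oxy]-3,5,5-trimethylcyclohex-2-en-1-one, via TBS dienol ether 7 (not isolated)
Conditions: LDA, THF, −78 °C; TBSOTf, −78 °C; then crude 7, mCPBA, NaHCO3, CH2Cl2, −20 °C
Reagents that add atoms: tert-butyldimethylsilyl trifluoromethanesulfonate, CC(C)(C)[Si](C)(C)OS(=O)(=O)C(F)(F)F; 3-chloroperbenzoic acid, OOC(=O)c1cccc(Cl)c1
Why: Kinetic α′-deprotonation (C3) with immediate O-silylation gives the cross-conjugated dienol ether, and Rubottom oxidation with 1,4-silyl migration installs the C3 silyloxy group, the peracid being expected to approach anti to the pseudo-axial C5 side chain (3,5-trans).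

Step 7
Reactants: 8 (4S,6R)-4-(2-bromoethyl)-6-[(tert-butyldimethylsilyl)oxy]-3,5,5-trimethylcyclohex-2-en-1-one
Product: 9 (1S,4S,6R)-4-(2-bromoethyl)-6-[(tert-butyldimethylsilyl)oxy]-3,5,5-trimethylcyclohex-2-en-1-ol
Conditions: NaBH4, CeCl3·7H2O, MeOH, −78 °C
Reagents that add atoms: none
Why: Luche 1,2-reduction of the enone, in which hydride should add anti to the neighbouring C3 silyloxy group and so place the C2 hydroxyl cis to C3–O and trans to the C5 side chain, the configuration the Claisen step needs.

Step 8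
Reactants: 9 (1S,4S,6R)-4-(2-bromoethyl)-6-[(tert-butyldimethylsilyl)oxy]-3,5,5-trimethylcyclohex-2-en-1-ol
Product: 10 (1S,4S,6R)-4-(2-bromoethyl)-6-[(tert-butyldimethylsilyl)oxy]-3,5,5-trimethylcyclohex-2-en-1-yl acetate
Conditions: Ac2O, pyridine, DMAP (cat.), CH2Cl2, 23 °C
Reagents that add atoms: acetic anhydride, CC(=O)OC(C)=O
Why: DMAP-catalysed acylation of the secondary allylic alcohol gives the only ester in the molecule, whose C=O and CH3 become C8 and C17.

Step 9
Reactants: 11 geraniol
Product: 12 geranyl 4-methoxybenzyl ether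
Conditions: NaH, 4-methoxybenzyl chloride, Bu4NI (cat.), THF, 0 → 23 °C
Reagents that add atoms: 4-methoxybenzyl chloride, COc1ccc(CCl)cc1
Why: Williamson ether synthesis protects the C15 oxygen as an ether that tolerates low-valent titanium, ylide, fluoride and hydride reagents.

Step 10
Reactants: 12 geranyl 4-methoxybenzyl ether
Product: 13 6,7-epoxygeranyl 4-methoxybenzyl ether (racemic at the epoxide)
Conditions: mCPBA (1.0 equiv), NaHCO3, CH2Cl2, −20 °C
Reagents that add atoms: 3-chloroperbenzoic acid, OOC(=O)c1cccc(Cl)c1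
Why: Prilezhaev epoxidation is selective for the remote, more electron-rich trisubstituted alkene, because the 2,3-alkene is deactivated by the allylic oxygen; the new stereocentre is destroyed in the next step.

Step 11
Reactants: 13 6,7-epoxygeranyl 4-methoxybenzyl ether
Product: 15 (4E)-6-[(4-methoxybenzyl)oxy]-4-methylhex-4-enal, via diol 14 (not isolated)
Conditions: H5IO6, THF/H2O, 0 °C
Reagents that add atoms: none
Why: Acid-promoted epoxide hydrolysis followed by periodate glycol cleavage removes the isopropylidene terminus as acetone and leaves the aldehyde whose carbon is the future C9.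

Step 12
Reactants: 15 (4E)-6-[(4-methoxybenzyl)oxy]-4-methylhex-4-enal
Product: 16 1-({[(2E)-6,6-dibromo-3-methylhex-2-en-1-yl]oxy}methyl)-4-methoxybenzene
Conditions: P(OPh)3, Br2, CH2Cl2, −78 °C; then 15, Et3N (0.2 equiv), −78 → 0 °C
Reagents that add atoms: bromine, BrBr
Why: Deoxygenative gem-dibromination of the aldehyde by the preformed bromophosphonium reagent (Appel-type), so that the alkene and the anisyl ring are not exposed to free bromine.

Step 13
Reactants: 10 (1S,4S,6R)-4-(2-bromoethyl)-6-[(tert-butyldimethylsilyl)oxy]-3,5,5-trimethylcyclohex-2-en-1-yl acetate; 16 1-({[(2E)-6,6-dibromo-3-methylhex-2-en-1-yl]oxy}methyl)-4-methoxybenzene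
Product: 17 (1S,4S,6R)-4-(2-bromoethyl)-6-[(tert-butyldimethylsilyl)oxy]-3,5,5-trimethylcyclohex-2-en-1-yl (2Z,6E)-8-[(4-methoxybenzyl)oxy]-6-methylocta-2,6-dien-2-yl ether
Conditions: TiCl4, TMEDA, Zn, PbCl2 (cat.), THF, 23 °C (16, 2.2 equiv)
Reagents that add atoms: none
Why: Takai alkylidenation of the acetate carbonyl by the titanium alkylidene generated from the gem-dibromide gives the ketone-type enol ether with the known Z preference (alkoxy and alkyl cis); no stereocentre is formed, and the primary bromide, silyl ether and alkenes are tolerated.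

Step 14
Reactants: 17 (Z)-enol ether bromide
Product: 19 {2-[ring-A (Z)-enol ether]ethyl}triphenylphosphonium iodide (17 with PPh3+ I− in place of Br), via alkyl iodide 18 (not isolated)
Conditions: NaI, PPh3, 2,6-lutidine (0.1 equiv), MeCN, 55 °C
Reagents that add atoms: triphenylphosphine, c1ccc(cc1)P(c1ccccc1)c1ccccc1; sodium iodide, [Na+].[I-]
Why: Finkelstein exchange followed by SN2 quaternisation of triphenylphosphine at the unhindered primary carbon C7, under buffered neutral conditions and below the temperature at which the allyl vinyl ether rearranges.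

Step 15
Reactants: 19 phosphonium iodide
Product: 22 (3S,5S,9R,10S)-3-[(tert-butyldimethylsilyl)oxy]-15-[(4-methoxybenzyl)oxy]-ent-labda-1,7,13E-triene, via keto phosphonium iodide 20 (not isolated), via keto ylide 21 (not isolated)
Conditions: diglyme, 2,6-lutidine (0.2 equiv), 140 °C; then −40 °C, KHMDS (1.1 equiv), → 23 °C (one flask)
Reagents that add atoms: none
Why: Heating 19 triggers a thermal Claisen rearrangement of the ketone-derived (Z)-allyl vinyl ether: the C2–O bond breaks while C9 bonds to C10 on the face that carried the C2 oxygen, which releases the C8 methyl ketone 1,6 to C7; KHMDS then forms the non-stabilised ylide at C7, which adds to C8 and expels Ph3P=O to give the C7=C8 bond. The closest known reaction types are the Claisen rearrangement of Takai-derived enol ethers of cyclohex-2-enols to quaternary γ,δ-unsaturated ketones and the intramolecular Wittig cyclisation of ω-oxoalkylphosphonium salts. Ring B closes by carbonyl olefination in the 6-exo mode (C7 adds to the C8 carbonyl, whose C=O lies outside the forming six-membered ring). C10 is set by suprafacial chirality transfer from C2; because the C2 oxygen is trans to the C5 side chain, C9 and C6 end up trans on ring A and the decalin is trans-fused. C9 is set by the Z enol ether reacting through the boat-like transition state, the chair being disfavoured because it would push the C8 methyl under ring A against the C3 silyloxy and C4 methyl groups. The step needs boat over chair selectivity and ring closure faster than enolisation of the methyl ketone; these rest on the Z geometry from step 13, the bulky C3–OTBS group and the easier deprotonation of the phosphonium salt compared with the ketone.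

Step 16
Reactants: 22 silyl ether
Product: 23 (3S,5S,9R,10S)-15-[(4-methoxybenzyl)oxy]-ent-labda-1,7,13E-trien-3-ol
Conditions: TBAF, THF, 50 °C
Reagents that add atoms: none
Why: Fluoride-induced desilylation frees the hindered allylic C3 alcohol, and the PMB ether is inert to fluoride.

Step 17
Reactants: 23 allylic alcohol
Product: 24 (5S,9R,10S)-15-[(4-methoxybenzyl)oxy]-ent-labda-1,7,13E-trien-3-one
Conditions: MnO2, CH2Cl2, 23 °C
Reagents that add atoms: none
Why: Manganese dioxide oxidises the allylic alcohol selectively to the Δ1-3-enone; the C3 stereocentre is deliberately erased, and C4 being quaternary leaves C2 as the only enolisable position for the next two steps.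

Step 18
Reactants: 24 Δ1-3-enone
Product: 26 (2S,5S,9R,10S)-2-hydroxy-15-[(4-methoxybenzyl)oxy]-ent-labda-7,13E-dien-3-one, via potassium enolate 25 (not isolated)
Conditions: K-Selectride, THF, −78 °C; then 2-(phenylsulfonyl)-3-phenyloxaziridine, −78 → −40 °C; H2O
Reagents that add atoms: 2-(phenylsulfonyl)-3-phenyloxaziridine, O=S(=O)(N1OC1c1ccccc1)c1ccccc1
Why: Conjugate hydride reduction gives the C2=C3 enolate regiospecifically, and electrophilic enolate hydroxylation by the N-sulfonyloxaziridine should occur on the face away from the axial C10 and C4 methyl groups, giving the equatorial C2–OH of the target.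

Step 19
Reactants: 26 α-hydroxy ketone
Product: 27 (2S,3R,5S,9R,10S)-15-[(4-methoxybenzyl)oxy]-ent-labda-7,13E-diene-2,3-diol
Conditions: K-Selectride (3 equiv), THF, −78 °C; H2O
Reagents that add atoms: none
Why: Reduction of the hindered 4,4-dimethyl-3-ketone with a bulky trialkylborohydride proceeds by equatorial attack and should give the axial C3 alcohol, cis to the C2 oxygen, as known for 3-oxo-4,4-dimethyl terpenoids.

Step 20
Reactants: 27 PMB ether diol
Product: 28 (2S,3R,5S,9R,10S)-ent-labda-7,13E-diene-2,3,15-triol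
Conditions: DDQ (1.1 equiv), CH2Cl2/pH 7 buffer, 0 °C
Reagents that add atoms: none
Why: Oxidative cleavage of the 4-methoxybenzyl ether by DDQ (hydride abstraction, then hydrolysis of the oxocarbenium ion) frees the C15 alcohol without touching the alkenes.

Step 21
Reactants: 28 triol
Product: 29 target, (2S,3R,5S,9R,10S)-2,15-diacetoxy-ent-labda-7,13E-dien-3-ol
Conditions: Ac2O (2.2 equiv), pyridine, CH2Cl2, −20 → 0 °C
Reagents that add atoms: acetic anhydride, CC(=O)OC(C)=O
Why: Selective acylation: the primary allylic C15–OH and the equatorial C2–OH should react, whereas the axial, neopentyl C3–OH next to the gem-dimethyl group should stay free.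

**Compound list**

1 | (R)-α-ionone, (3E)-4-[(1R)-2,6,6-trimethylcyclohex-2-en-1-yl]but-3-en-2-one | CC(=O)/C=C/[C@@H]1C(C)(C)CCC=C1C | starting material
2 | (R)-7,8-dihydro-α-ionone, 4-[(1R)-2,6,6-trimethylcyclohex-2-en-1-yl]butan-2-one | CC(=O)CC[C@@H]1C(C)(C)CCC=C1C | intermediate
3 | (4R)-3,5,5-trimethyl-4-(3-oxobutyl)cyclohex-2-en-1-one | CC(=O)CC[C@@H]1C(C)(C)CC(=O)C=C1C | intermediate
4 | 2-[(1R)-2,6,6-trimethyl-4-oxocyclohex-2-en-1-yl]ethyl acetate | CC(=O)OCC[C@@H]1C(C)(C)CC(=O)C=C1C | intermediate
5 | (4R)-4-(2-hydroxyethyl)-3,5,5-trimethylcyclohex-2-en-1-one | OCC[C@@H]1C(C)(C)CC(=O)C=C1C | intermediate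
6 | (4R)-4-(2-bromoethyl)-3,5,5-trimethylcyclohex-2-en-1-one | BrCC[C@@H]1C(C)(C)CC(=O)C=C1C | intermediate
7 | cross-conjugated TBS dienol ether of 6 (silyloxy at C2, C2=C3 and C1=C10 double bonds, C5 unchanged) | BrCC[C@@H]1C(C)(C)C=C(O[Si](C)(C)C(C)(C)C)C=C1C | intermediate
8 | (4S,6R)-4-(2-bromoethyl)-6-[(tert-butyldimethylsilyl)oxy]-3,5,5-trimethylcyclohex-2-en-1-one (C3–OTBS trans to the C5 side chain) | BrCC[C@@H]1C(C)(C)[C@@H](O[Si](C)(C)C(C)(C)C)C(=O)C=C1C | intermediate
9 | (1S,4S,6R)-4-(2-bromoethyl)-6-[(tert-butyldimethylsilyl)oxy]-3,5,5-trimethylcyclohex-2-en-1-ol (C2–OH cis to C3–O, trans to the side chain) | BrCC[C@@H]1C(C)(C)[C@@H](O[Si](C)(C)C(C)(C)C)[C@@H](O)C=C1C | intermediate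
10 | (1S,4S,6R)-4-(2-bromoethyl)-6-[(tert-butyldimethylsilyl)oxy]-3,5,5-trimethylcyclohex-2-en-1-yl acetate | BrCC[C@@H]1C(C)(C)[C@@H](O[Si](C)(C)C(C)(C)C)[C@@H](OC(C)=O)C=C1C | intermediate
11 | geraniol, (2E)-3,7-dimethylocta-2,6-dien-1-ol | CC(C)=CCC/C(C)=C/CO | starting material
12 | geranyl 4-methoxybenzyl ether | CC(C)=CCC/C(C)=C/COCc1ccc(OC)cc1 | intermediate
13 | 6,7-epoxygeranyl 4-methoxybenzyl ether (racemic at C6) | CC1(C)OC1CC/C(C)=C/COCc1ccc(OC)cc1 | intermediate
14 | (6E)-8-[(4-methoxybenzyl)oxy]-2,6-dimethyloct-6-ene-2,3-diol (racemic) | CC(C)(O)C(O)CC/C(C)=C/COCc1ccc(OC)cc1 | intermediate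
15 | (4E)-6-[(4-methoxybenzyl)oxy]-4-methylhex-4-enal | O=CCC/C(C)=C/COCc1ccc(OC)cc1 | intermediate
16 | 1-({[(2E)-6,6-dibromo-3-methylhex-2-en-1-yl]oxy}methyl)-4-methoxybenzene | BrC(Br)CC/C(C)=C/COCc1ccc(OC)cc1 | intermediate
17 | (1S,4S,6R)-4-(2-bromoethyl)-6-[(tert-butyldimethylsilyl)oxy]-3,5,5-trimethylcyclohex-2-en-1-yl (2Z,6E)-8-[(4-methoxybenzyl)oxy]-6-methylocta-2,6-dien-2-yl ether | BrCC[C@@H]1C(C)(C)[C@@H](O[Si](C)(C)C(C)(C)C)[C@@H](O/C(C)=C\CC/C(C)=C/COCc2ccc(OC)cc2)C=C1C | intermediate
18 | alkyl iodide corresponding to 17 (I in place of Br) | ICC[C@@H]1C(C)(C)[C@@H](O[Si](C)(C)C(C)(C)C)[C@@H](O/C(C)=C\CC/C(C)=C/COCc2ccc(OC)cc2)C=C1C | intermediate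
19 | triphenylphosphonium iodide corresponding to 17 (PPh3+ I− in place of Br) | [I-].c1ccccc1[P+](c1ccccc1)(c1ccccc1)CC[C@@H]1C(C)(C)[C@@H](O[Si](C)(C)C(C)(C)C)[C@@H](O/C(C)=C\CC/C(C)=C/COCc2ccc(OC)cc2)C=C1C | intermediate
20 | keto phosphonium iodide, Claisen product of 19 (C9–C10 bond formed on the former C2–O face, C10 quaternary, C1=C2 alkene, C8 methyl ketone, C3–OTBS, C7–PPh3+) | COc1ccc(COC/C=C(\C)CC[C@H](C(C)=O)[C@]2(C)C=C[C@H](O[Si](C)(C)C(C)(C)C)C(C)(C)[C@H]2CC[P+](c2ccccc2)(c2ccccc2)c2ccccc2)cc1.[I-] | intermediate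
21 | keto ylide from 20 (C7=PPh3) | COc1ccc(COC/C=C(\C)CC[C@H](C(C)=O)[C@]2(C)C=C[C@H](O[Si](C)(C)C(C)(C)C)C(C)(C)[C@H]2CC=P(c2ccccc2)(c2ccccc2)c2ccccc2)cc1 | intermediate
22 | (3S,5S,9R,10S)-3-[(tert-butyldimethylsilyl)oxy]-15-[(4-methoxybenzyl)oxy]-ent-labda-1,7,13E-triene | COc1ccc(COC/C=C(\C)CC[C@@H]2C(C)=CC[C@@H]3C(C)(C)[C@@H](O[Si](C)(C)C(C)(C)C)C=C[C@@]23C)cc1 | intermediate
23 | (3S,5S,9R,10S)-15-[(4-methoxybenzyl)oxy]-ent-labda-1,7,13E-trien-3-ol | COc1ccc(COC/C=C(\C)CC[C@@H]2C(C)=CC[C@@H]3C(C)(C)[C@@H](O)C=C[C@@]23C)cc1 | intermediate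
24 | (5S,9R,10S)-15-[(4-methoxybenzyl)oxy]-ent-labda-1,7,13E-trien-3-one | COc1ccc(COC/C=C(\C)CC[C@@H]2C(C)=CC[C@@H]3C(C)(C)C(=O)C=C[C@@]23C)cc1 | intermediate
25 | potassium C2=C3 enolate of the 1,2-dihydro derivative of 24 | COc1ccc(COC/C=C(\C)CC[C@@H]2C(C)=CC[C@@H]3C(C)(C)C([O-])=CC[C@@]23C)cc1.[K+] | intermediate
26 | (2S,5S,9R,10S)-2-hydroxy-15-[(4-methoxybenzyl)oxy]-ent-labda-7,13E-dien-3-one (2-OH equatorial) | COc1ccc(COC/C=C(\C)CC[C@@H]2C(C)=CC[C@@H]3C(C)(C)C(=O)[C@@H](O)C[C@@]23C)cc1 | intermediate
27 | (2S,3R,5S,9R,10S)-15-[(4-methoxybenzyl)oxy]-ent-labda-7,13E-diene-2,3-diol (2-OH equatorial, 3-OH axial, cis) | COc1ccc(COC/C=C(\C)CC[C@@H]2C(C)=CC[C@@H]3C(C)(C)[C@@H](O)[C@@H](O)C[C@@]23C)cc1 | intermediate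
28 | (2S,3R,5S,9R,10S)-ent-labda-7,13E-diene-2,3,15-triol | OC/C=C(\C)CC[C@@H]1C(C)=CC[C@@H]2C(C)(C)[C@@H](O)[C@@H](O)C[C@@]12C | intermediate
29 | (2S,3R,5S,9R,10S)-2,15-diacetoxy-ent-labda-7,13E-dien-3-ol (CNP0254679.1) | CC(=O)OC/C=C(\C)CC[C@@H]1C(C)=CC[C@@H]2C(C)(C)[C@@H](O)[C@@H](OC(C)=O)C[C@@]12C | target

**Step count**

Total steps: 21. Longest linear sequence: 17 (steps 1–8 and 13–21); steps 9–12 make the side-chain fragment.

**Steps most likely to fail, with fallbacks**

Step 15. The boat-like and chair-like transition states of the [3,3] shift may not be well discriminated, which would erode the C9 configuration. Proton transfer from the new methyl ketone to the ylide may also compete with ring closure, epimerising C9 or stalling the cyclisation. The fallback sets out from 17 and comes back to the route at 22. Heating 17 alone (toluene, 2,6-lutidine, 140 °C) should give the Claisen bromo ketone F1, at which stage the C9 epimers can be checked and separated. Kornblum oxidation (AgBF4, DMSO, then Et3N) should convert the primary bromide into the keto aldehyde F2. Intramolecular McMurry coupling (TiCl3(DME)1.5, Zn–Cu, DME, reflux, high dilution) then joins C7 and C8 reductively, with no basic olefination reagent, and gives 22.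

Step 13. Alkylidenation of the hindered acetate, flanked by the silyloxy group and the alkene, may be slow, so that the titanium reagent is consumed by reduction and homocoupling and the Z geometry is eroded. The fallback sets out from 9 and 15 and comes back at 17. Wittig iodo-olefination of aldehyde 15 with (1-iodoethyl)triphenylphosphonium iodide and NaHMDS (THF, −78 °C) should give the (Z)-vinyl iodide F3. Copper-catalysed C–O coupling of alcohol 9 with F3 (CuI, 3,4,7,8-tetramethyl-1,10-phenanthroline, Cs2CO3, toluene, 80 °C) proceeds with retention of alkene geometry and gives 17; steps 8 and 12 are then not needed.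

Step 7. Facial selectivity of hydride addition may be poor, giving the C2 epimer, which would deliver C9 to the wrong face of C10 in step 15. The fallback sets out from 8 and comes back at 10. If the reduction gives mainly the epimeric alcohol F4 (C2–OH cis to the side chain), it is used instead: Mitsunobu reaction with acetic acid (PPh3, DIAD, toluene, 0 °C) should invert C2 and give acetate 10 directly, so step 8 is skipped.

**Further compounds**

F1 | step 15 | Claisen bromo ketone (as 20, with CH2CH2Br in place of CH2CH2PPh3+ I−) | COc1ccc(COC/C=C(\C)CC[C@H](C(C)=O)[C@]2(C)C=C[C@H](O[Si](C)(C)C(C)(C)C)C(C)(C)[C@H]2CCBr)cc1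
F2 | step 15 | keto aldehyde (as F1, with CH2CHO in place of CH2CH2Br) | COc1ccc(COC/C=C(\C)CC[C@H](C(C)=O)[C@]2(C)C=C[C@H](O[Si](C)(C)C(C)(C)C)C(C)(C)[C@H]2CC=O)cc1
F3 | step 13 | 1-({[(2E,6Z)-7-iodo-3-methylocta-2,6-dien-1-yl]oxy}methyl)-4-methoxybenzene | C/C(I)=C/CC/C(C)=C/COCc1ccc(OC)cc1
F4 | step 7 | (1R,4S,6R)-4-(2-bromoethyl)-6-[(tert-butyldimethylsilyl)oxy]-3,5,5-trimethylcyclohex-2-en-1-ol | BrCC[C@@H]1C(C)(C)[C@@H](O[Si](C)(C)C(C)(C)C)[C@H](O)C=C1C
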